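## Structural features

Hispidulin 7-sulfate is a flavone: a benzene ring (ring A) fused through C4a–C8a to a 4-pyranone (ring C), which carries a 4-hydroxyphenyl group (ring B) on C2 through the single bond C2–C1'. There is no stereocentre, so the problem is one of regiochemistry and of telling oxygen atoms apart. Ring A is substituted on three adjacent carbons: a hydroxyl on C5 that is hydrogen-bonded to the C4 carbonyl, a methoxy group on C6 and the hydrogen sulfate on O7; only C8 carries hydrogen. The fragile parts are the aryl sulfate monoester (strongly acidic, very polar, solvolysed by hot acid) and the C6 methyl ether next to the chelated O5, which Lewis acids can remove. The 5,6,7-oxygen pattern as a whole can also be isomerised by hot mineral acid to the 5,7,8-pattern through ring opening and reclosure (Wessely–Moser rearrangement). The difficulty is twofold: the methoxy group must end on C6 and not on C8, which is ambiguous whenever ring C is closed through one of two ortho hydroxyls of a phloroglucinol-type ring A, and the sulfate must go to O7 alone among three phenolic oxygens. The key step uses the fact that C8a is the only hydrogen-bearing carbon ortho to the acyl-bearing C4a once O5 is blocked, and that it lies para to the methoxy-bearing C6. The O1–C8a bond can therefore be made last, by oxidation, on a ring A that carries only the oxygens of C5, C6 and C7 and that derives from a symmetric 2-methoxyresorcinol unit, which can be acylated in only one way.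

## Logic of the disconnections

12 ⇒ 10 (through 11). The O7–S bond is cut first, and the free 4'-hydroxyl is traded for an ester. The sulfate monoester is the most fragile and most polar function, so it belongs in the last operation. Going back to 10 gives a neutral, chromatographable flavone in which the three phenolic oxygens already differ: O4' is acylated, O5 is tied up in the hydrogen bond to the C4 carbonyl, O7 is free. The forward step must sulfate O7 only and then remove the ester with a base mild enough to leave the S–O bond alone; 11 is not isolated.

10 ⇒ 9. The O–H bonds at O5 and O7 are replaced by O–isopropyl bonds. Ring A has to pass through enolate chemistry and an oxidation with non-acidic, electron-releasing oxygens, and O5 must stay blocked until ring C exists. The forward step must cleave two secondary alkyl ethers while the methyl ether between them and the aryl ester survive.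

9 ⇒ 8. The O1–C8a bond is cut; this is the strategic disconnection. It opens ring C to an acyclic 1,3-diketone, and ring A then needs one oxygen fewer, so the choice between two ortho hydroxyls that plagues the classical closure never arises. The skeletons of 8 and 9 were checked atom by atom: the ring A ketone carbon of 8 becomes C4, the methylene C3, the ring B carbonyl C2, and the carbon that receives oxygen is the one para to the methoxy-bearing carbon. Nothing in the two structures needs correcting. Three design points are kept or tightened:
- O5 stays alkylated, because a free O5 would close ring C by plain acid-catalysed dehydration and give the 7,8-dioxygenated isomer.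
- The ring B oxygen stays acylated, which keeps ring B out of the oxidation.
- 8 is electrolysed as the neutral diketone without base, because an enolate would be oxidised at C3 first.

One qualification: the C6 methoxy group is flanked on both sides and twisted out of the ring plane, so its para activation of C8a is weaker than a flat drawing suggests. The closure relies on the tether and on the stability of the cyclohexadienyl radical as much as on ground-state charge density. The demand on the forward step is a dehydrogenative C–O bond formation at an unfunctionalised arene carbon, selective for ring A.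

8 ⇒ 4 + 7. The C2–C3 bond (methylene carbon to ring B carbonyl) is cut, the retron of a Claisen-type acylation. This separates the molecule into a ring A methyl ketone and a ring B acid chloride of similar size. The forward step must acylate the enolate on carbon and must not touch the hindered ester of 7.

4 ⇒ 2 + 3. The two O–C(isopropyl) bonds are cut, which returns 2 and two molecules of 3. The isopropyl groups are large enough to discourage ipso attack at C5 in the key step and can later be removed in the presence of a methyl ether. The forward step must alkylate the hydroxyl chelated to the acetyl group as well as the free one, so 3 is needed in at least twofold amount.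

2 ⇒ 1. The aryl–acyl bond (C4a–C4 in the final numbering) is cut. In 1 the two positions that are ortho to one hydroxyl and para to the other are equivalent, and the carbon para to the methoxy group is meta to both hydroxyls, so only one monoketone can form. The forward step must stop after one acylation.

7 ⇒ 6 ⇒ 5. The C–Cl bond and then the phenolic O–acyl bond are cut. This leads to a bulk hydroxy acid; the forward steps must acylate the phenol in the presence of the carboxylate and then activate the acid without harming the ester.

## Other disconnections considered

Alternative 1: The cut removes ring A. Bonds C8–C8a and C4a–C5 are broken, leaving a pyranone that already holds ring C and ring B, 2-[4-(benzyloxy)phenyl]-6-(methanesulfonyl)-4H-pyran-4-one A2, and a trioxygenated four-carbon diene, 1,2-dimethoxy-1,3-bis(trimethylsilyloxy)buta-1,3-diene A3. In the forward step the CH2 terminus of A3 would add to the sulfonyl-bearing carbon of A2, and the sulfonyl group would leave by addition–elimination. The neighbouring pyranone carbon would then be acylated by the ester-level carbon of the diene, which sheds its silyl and methoxy groups, and tautomerisation would give 4'-O-benzylhispidulin A1.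
- In its favour: A1 has O5 and O7 free, so no dealkylation next to the C6 methoxy group is needed; on this point it is better than the chosen plan.
- In its favour: the position of the methoxy group is fixed by the constitution of A3 and by the polarity match, which is equal to the chosen plan in regiochemical certainty.
- In its favour: the reaction belongs to a known family (cyclocondensation of bis(silyloxy)dienes with 1,3-dielectrophiles), so it is mechanistically better founded than an unprecedented anodic closure.
- Against it: the ring-closing acylation asks the α-carbon of a vinylogous ester for nucleophilicity it hardly has, and it competes with closure through oxygen and with arrest at the open-chain stage.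
- Against it: A3 is a hydrolytically labile diene that needs two silylations, and A2 needs its own sequence (pyranone construction, thioether, oxidation).
- Step economy: after A1, sulfation and hydrogenolysis would reach 12 in two operations, the same as after 9 in the chosen plan. The overall count is expected to be higher because two non-trivial partners must be made.

Alternative 2: Three bonds of ring C are cut, C4a–C4, C4–C3 and O1–C2. The pieces are 2-iodo-4-methoxy-3,5-bis(methoxymethoxy)phenol A5, 1-(benzyloxy)-4-ethynylbenzene A6 and carbon monoxide A7. In the forward step PdCl2(PPh3)2 and CuI with Et2NH would take A5 through oxidative addition to zerovalent palladium (formed in the flask from the divalent palladium precatalyst), insertion of A7, alkynyl transfer from A6 and reductive elimination. The free phenol would then add in the 6-endo mode to the alkynyl ketone so formed and give 2-[4-(benzyloxy)phenyl]-6-methoxy-5,7-bis(methoxymethoxy)-4H-chromen-4-one A4.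
- In its favour: this reaction type has precedent for flavones, and it assembles ring C from three components in one step; on precedent and on convergence it is better than the chosen plan.
- In its favour: the phenol that precedes A5 is symmetric, so iodination can give only one product and the 6-methoxy pattern is unambiguous; this is equal to the chosen plan.
- Against it: A5 carries four oxygens on one ring and is far from any cheap building block.
- Against it: its C–I bond lies between two oxygen substituents on a very electron-rich ring, which slows oxidative addition and CO insertion. Direct alkynylation without A7 and 5-exo closure of the alkynyl ketone are credible competitors.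
- Against it: A7 under pressure and the volatile carcinogenic alkylating agent needed for the acetal groups make it poorer on safety.
- Step economy: after A4 three operations remain (acetal removal, sulfation, hydrogenolysis) against two in the chosen plan, and the route to A5 adds several more.

Alternative 3: The cut again takes ring C apart, at C8a–O1, C4a–C4 and O1–C2. The pieces are 3,5-bis(benzyloxy)-4-methoxybenzyne A10, released from 3,5-bis(benzyloxy)-4-methoxy-2-(trimethylsilyl)phenyl trifluoromethanesulfonate A9, and 3-{4-[(2,2-dimethylpropanoyl)oxy]phenyl}prop-2-ynoic acid A11. In the forward step fluoride would trigger 1,2-elimination of A9. The carboxylate of A11 would add to the carbon of A10 remote from the neighbouring benzyloxy group, and the aryl anion formed ortho to that group would take the acyl group from oxygen (net insertion into the acyl C–O bond). The o-acylphenoxide would then add 6-endo to the triple bond to give 4-[5,7-bis(benzyloxy)-6-methoxy-4-oxo-4H-chromen-2-yl]phenyl 2,2-dimethylpropanoate A8.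
- In its favour: no transition metal, no oxidant and near-ambient temperature; on mildness it is equal to or better than an electrolysis.
- In its favour: the known polarisation of 3-alkoxyarynes places O1 next to C8 and the acyl group next to the C5 oxygen, equal to the chosen plan in regiochemistry.
- In its favour: A8 keeps the same ester, and its benzyl ethers would later be removed by hydrogenolysis, which cannot touch the methyl ether; on this count it is better than the boron trihalide step of the chosen plan.
- Against it: A9 is a pentasubstituted benzene with adjacent silyl and triflate groups and needs a long sequence of its own, so step economy is clearly worse.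
- Against it: A11 can decarboxylate, and its carboxylate can simply be arylated if the aryl anion is protonated before acyl transfer, in which case no ring forms.
- Against it: the acyl shift passes through a strained four-membered transition structure beside a bulky benzyloxy group.
- Mechanistically it is a cascade of known elementary steps and so less speculative than the chosen key step, but it asks more of its starting materials.

Key step: step 6

Remark on the chemistry: the target is drawn as the free hydrogen sulfate; aryl hydrogen sulfates are strong acids, so the compound would in practice be stored as its potassium salt, and the acidification and desalting that end step 8 are taken to deliver the drawn protonation state.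

## Route

Step 1
Reactants: 1 2-methoxybenzene-1,3-diol (2-methoxyresorcinol)
Product: 2 1-(2,4-dihydroxy-3-methoxyphenyl)ethan-1-one
Conditions: AcOH, BF3·OEt2, 90 °C; then aq. NaOAc
Reagents that add atoms: acetic acid, CC(=O)O
Why: Friedel–Crafts-type C-acylation of a resorcinol (Nencki-type); the two activated positions are equivalent by symmetry, the carbon para to the methoxy group is meta to both hydroxyls, and the ketone deactivates the ring toward a second acylation. Acetic acid is used as acyl source so that no phenolic acetate has to be hydrolysed.

Step 2
Reactants: 2 1-(2,4-dihydroxy-3-methoxyphenyl)ethan-1-one, 3 2-bromopropane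
Product: 4 1-[3-methoxy-2,4-di(propan-2-yloxy)phenyl]ethan-1-one
Conditions: 2-bromopropane (3 equiv in all), K2CO3 (3 equiv), KI (cat.), DMF, 60 °C
Reagents that add atoms: 2-bromopropane (second equivalent), CC(C)Br
Why: Twofold Williamson ether synthesis in one flask: each of the two phenoxides takes one isopropyl group, so two molecules of 2-bromopropane are consumed per molecule of 2, and a third is charged because part of the secondary bromide is lost to E2 elimination. The hydroxyl chelated to the acetyl group reacts more slowly and sets the temperature and time, and the carbonate is too weak to enolise the ketone.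

Step 3
Reactants: 5 4-hydroxybenzoic acid
Product: 6 4-[(2,2-dimethylpropanoyl)oxy]benzoic acid
Conditions: PivCl, NaOH, H2O/THF, 0 °C; then HCl to pH 2
Reagents that add atoms: pivaloyl chloride (2,2-dimethylpropanoyl chloride), CC(C)(C)C(=O)Cl
Why: Schotten–Baumann O-acylation of the phenoxide of the dianion; any mixed anhydride formed at the carboxylate is hydrolysed in the aqueous base, while the hindered aryl pivalate survives the cold, brief exposure.

Step 4
Reactants: 6 4-[(2,2-dimethylpropanoyl)oxy]benzoic acid
Product: 7 4-(chlorocarbonyl)phenyl 2,2-dimethylpropanoate
Conditions: (COCl)2, DMF (cat.), CH2Cl2, 0 °C to rt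
Reagents that add atoms: oxalyl chloride, O=C(Cl)C(=O)Cl
Why: Acid chloride formation through the Vilsmeier-type chloroiminium species generated from catalytic DMF; the conditions are non-nucleophilic, so the pivalate is untouched and the volatile by-products leave on evaporation.

Step 5
Reactants: 4 1-[3-methoxy-2,4-di(propan-2-yloxy)phenyl]ethan-1-one, 7 4-(chlorocarbonyl)phenyl 2,2-dimethylpropanoate
Product: 8 4-{3-[3-methoxy-2,4-di(propan-2-yloxy)phenyl]-3-oxopropanoyl}phenyl 2,2-dimethylpropanoate
Conditions: LiN(SiMe3)2 (2.2 equiv), THF, −78 °C; then 7, −78 to 0 °C; then 1 M HCl
Reagents that add atoms: none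
Why: Claisen-type C-acylation of a ketone lithium enolate by an aroyl chloride; the second equivalent of base converts the more acidic 1,3-diketone into its lithium chelate and drives the reaction, and the hindered pivalate is a far poorer electrophile than the acid chloride at −78 °C. The product should exist largely as its chelated enol.

Step 6
Reactants: 8 4-{3-[3-methoxy-2,4-di(propan-2-yloxy)phenyl]-3-oxopropanoyl}phenyl 2,2-dimethylpropanoate
Product: 9 4-[6-methoxy-4-oxo-5,7-di(propan-2-yloxy)-4H-chromen-2-yl]phenyl 2,2-dimethylpropanoate
Conditions: graphite anode, Pt cathode, undivided cell, constant current (5 mA cm−2, 2.2 F mol−1), Bu4NBF4 (0.1 M), (CF3)2CHOH, 25 °C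
Reagents that add atoms: none
Why: Proposed new method: one-electron oxidation at the anode should occur at the trialkoxy-substituted ring A of 8, the most easily oxidised π-system, and give an arene radical cation that (CF3)2CHOH stabilises and does not trap; the oxygen attached to C2 (enol hydroxyl or, in the other tautomer, carbonyl oxygen) then adds to C8a, and the cyclohexadienyl radical, stabilised by the C6 methoxy group para to the new bond and by the C4 carbonyl, is oxidised again and loses the C8a proton to restore aromaticity (ECEC sequence, with H2 evolved at the cathode). The closest known reaction types are the anodic dehydrogenative lactonisation of biaryl-2-carboxylic acids to benzocoumarins and the anodic cyclisation of anilides to benzoxazoles, in both of which an oxygen nucleophile bonds to an unfunctionalised arene carbon; a 1,3-diketone oxygen has not been used in this way. Ring C closes in a 6-endo-trig mode onto the C4a=C8a bond through a planar tether of sp2 atoms. No stereocentre is formed. The step needs chemoselectivity for ring A over the enol carbon C3 and over ring B, which the three alkoxy donors on ring A, the ester on ring B and the base-free medium (no enolate) should secure. It also needs site selectivity for C8a over ipso attack at the isopropoxy-bearing C5, which the bulk of the isopropyl group and the irreversible second oxidation and proton loss available only after attack at C8a should secure. Limiting the charge to little more than 2 F mol−1 should restrain over-oxidation of 9, which has no internal nucleophile left.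

Step 7
Reactants: 9 4-[6-methoxy-4-oxo-5,7-di(propan-2-yloxy)-4H-chromen-2-yl]phenyl 2,2-dimethylpropanoate
Product: 10 4-(5,7-dihydroxy-6-methoxy-4-oxo-4H-chromen-2-yl)phenyl 2,2-dimethylpropanoate
Conditions: BCl3 (4 equiv), CH2Cl2, −78 to 0 °C; then ice/H2O
Reagents that add atoms: none
Why: Lewis-acid ether cleavage; BCl3 ionises secondary alkyl aryl ethers (the isopropyl group leaves as 2-chloropropane) much faster than methyl ethers, the O5 ether is further activated by chelation of boron to the C4 carbonyl, and the aryl pivalate and the flavone core are inert at or below 0 °C, where acid-induced isomerisation of the oxygen pattern is not expected.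

Step 8
Reactants: 10 4-(5,7-dihydroxy-6-methoxy-4-oxo-4H-chromen-2-yl)phenyl 2,2-dimethylpropanoate
Product: 12 5-hydroxy-2-(4-hydroxyphenyl)-6-methoxy-4-oxo-4H-chromen-7-yl hydrogen sulfate (hispidulin 7-sulfate), via hispidulin 4'-pivalate 7-sulfate 11 (not isolated)
Conditions: SO3·pyridine (3 equiv), pyridine, 25 °C; then MeOH, K2CO3, 40 °C; then 1 M HCl to pH 2, 0 °C, C18 desalting
Reagents that add atoms: sulfur trioxide–pyridine complex, O=S(=O)([O-])[n+]1ccccc1
Why: O-sulfation of a phenol with a sulfur trioxide–amine complex; O7 is the only free, unhindered and most acidic hydroxyl, because O5 is held in the hydrogen bond to the C4 carbonyl and O4' is acylated. Base-mediated methanolysis (transesterification) of the activated aryl pivalate then frees O4' without touching the aryl sulfate monoanion, which resists alkaline solvolysis, and cold acidification gives the drawn form.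

## Compound list

1 | 2-methoxybenzene-1,3-diol (2-methoxyresorcinol) | COc1c(O)cccc1O | starting material
2 | 1-(2,4-dihydroxy-3-methoxyphenyl)ethan-1-one | COc1c(O)ccc(C(C)=O)c1O | intermediate
3 | 2-bromopropane | CC(C)Br | starting material
4 | 1-[3-methoxy-2,4-di(propan-2-yloxy)phenyl]ethan-1-one | COc1c(OC(C)C)ccc(C(C)=O)c1OC(C)C | intermediate
5 | 4-hydroxybenzoic acid | O=C(O)c1ccc(O)cc1 | starting material
6 | 4-[(2,2-dimethylpropanoyl)oxy]benzoic acid | CC(C)(C)C(=O)Oc1ccc(C(=O)O)cc1 | intermediate
7 | 4-(chlorocarbonyl)phenyl 2,2-dimethylpropanoate | CC(C)(C)C(=O)Oc1ccc(C(=O)Cl)cc1 | intermediate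
8 | 4-{3-[3-methoxy-2,4-di(propan-2-yloxy)phenyl]-3-oxopropanoyl}phenyl 2,2-dimethylpropanoate | COc1c(OC(C)C)ccc(C(=O)CC(=O)c2ccc(OC(=O)C(C)(C)C)cc2)c1OC(C)C | intermediate
9 | 4-[6-methoxy-4-oxo-5,7-di(propan-2-yloxy)-4H-chromen-2-yl]phenyl 2,2-dimethylpropanoate | COc1c(OC(C)C)cc2oc(-c3ccc(OC(=O)C(C)(C)C)cc3)cc(=O)c2c1OC(C)C | intermediate
10 | 4-(5,7-dihydroxy-6-methoxy-4-oxo-4H-chromen-2-yl)phenyl 2,2-dimethylpropanoate | COc1c(O)cc2oc(-c3ccc(OC(=O)C(C)(C)C)cc3)cc(=O)c2c1O | intermediate
11 | 4-[5-hydroxy-6-methoxy-4-oxo-7-(sulfooxy)-4H-chromen-2-yl]phenyl 2,2-dimethylpropanoate (present in the flask as its pyridinium salt, not isolated) | COc1c(OS(=O)(=O)O)cc2oc(-c3ccc(OC(=O)C(C)(C)C)cc3)cc(=O)c2c1O | intermediate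
12 | 5-hydroxy-2-(4-hydroxyphenyl)-6-methoxy-4-oxo-4H-chromen-7-yl hydrogen sulfate (hispidulin 7-sulfate) | COc1c(OS(=O)(=O)O)cc2oc(-c3ccc(O)cc3)cc(=O)c2c1O | target

No compound of the route contains a stereocentre.

## Step count and risk

Total step count: 8 (steps 1 and 2 for ring A, steps 3 and 4 for ring B, steps 5 to 8 after the fragments are joined).
Longest linear sequence: 6 steps (1 → 2 → 4 → 8 → 9 → 10 → 12, steps 1, 2, 5, 6, 7, 8). The branch from 5 is equally long (steps 3, 4, 5, 6, 7, 8).

Least certain steps:

Step 6 (key step, proposed new method). What may go wrong:
- Oxidation at the enolised diketone instead of ring A, followed by coupling or oligomerisation at C3.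
- Ipso attack of the oxygen at the isopropoxy-bearing C5 with loss of the isopropyl group, which would build the 7,8-dioxygenated ring pattern.
- Oxidative loss of an isopropyl group from the radical cation.
- Slow closure, because C8a is meta to the two in-plane alkoxy donors and para only to the twisted methoxy group, so the radical cation has little charge there and may decay before it is trapped.

Fallback, with known chemistry only: the oxygen on C8a is installed on ring A before ring C is made. It sets out from 1 (using 3 and 7) and returns to the route at 9.
- Double alkylation of 1 with two molecules of 3 (K2CO3, DMF, 60 °C) should give 2-methoxy-1,3-di(propan-2-yloxy)benzene F1.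
- Sterically controlled C–H borylation ([Ir(OMe)(cod)]2, 4,4'-di-tert-butyl-2,2'-bipyridine, B2pin2, THF, 80 °C) should functionalise the only carbon without an ortho substituent, the one para to the methoxy group, and give 2-[4-methoxy-3,5-di(propan-2-yloxy)phenyl]-4,4,5,5-tetramethyl-1,3,2-dioxaborolane F2.
- Oxidation (H2O2, NaOH, THF/H2O, 0 °C) should give 4-methoxy-3,5-di(propan-2-yloxy)phenol F3.
- Ortho-acetylation (AcOH, BF3·OEt2, 60 °C), possible at two equivalent positions, should give 1-[6-hydroxy-3-methoxy-2,4-di(propan-2-yloxy)phenyl]ethan-1-one F4.
- Acylation of its lithium dianion with 7 (LiN(SiMe3)2, 3 equiv, THF, −78 to 0 °C; Baker–Venkataraman-type diketone synthesis) should give 4-{3-[6-hydroxy-3-methoxy-2,4-di(propan-2-yloxy)phenyl]-3-oxopropanoyl}phenyl 2,2-dimethylpropanoate F5.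
- Acid-catalysed cyclodehydration (TsOH cat., toluene, 80 °C) should give 9. Only one hydroxyl is free, so the closure cannot produce the 8-methoxy isomer.

Step 5. What may go wrong: acylation of the enolate on oxygen instead of carbon, acylation of the silylamide base by 7, or a second acylation of the diketonate, all of which lower the amount of 8. Fallback, from 4 and 7 back to 8, by aldol addition and oxidation instead of acylation:
- Reduction of 7 (LiAlH(O-t-Bu)3, THF, −78 °C) should give 4-formylphenyl 2,2-dimethylpropanoate F6.
- Addition of the lithium enolate of 4 (LiN(SiMe3)2, THF, −78 °C, cold quench) should give racemic 4-{1-hydroxy-3-[3-methoxy-2,4-di(propan-2-yloxy)phenyl]-3-oxopropyl}phenyl 2,2-dimethylpropanoate F7.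
- Oxidation of the secondary alcohol (Dess–Martin periodinane, CH2Cl2, rt) should give 8.

Step 7. What may go wrong: demethylation at O6, assisted by the boron chelate between O5 and the C4 carbonyl, or incomplete cleavage of the unactivated O7 ether. Fallback, from 2 back to 10, with ethers that are removed without any Lewis acid:
- Benzylation of 2 (BnBr, K2CO3, DMF, 60 °C) should give 1-[2,4-bis(benzyloxy)-3-methoxyphenyl]ethan-1-one F8.
- Acylation with 7 under the conditions of step 5 should give 4-{3-[2,4-bis(benzyloxy)-3-methoxyphenyl]-3-oxopropanoyl}phenyl 2,2-dimethylpropanoate F9.
- Ring closure as in step 6 (or through the hydroxylated series of the fallback to step 6) should give 4-[5,7-bis(benzyloxy)-6-methoxy-4-oxo-4H-chromen-2-yl]phenyl 2,2-dimethylpropanoate F10, the same compound as A8.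
- Hydrogenolysis (H2, Pd/C, EtOAc, rt), which cannot cleave the methyl ether, should give 10.

Benzylic ethers are more exposed than isopropyl ethers to fragmentation at the anode, which is why they are not the first choice.

Step 8. What may go wrong: incomplete sulfation or additional sulfation of the chelated O5, loss of the sulfate by acid-catalysed solvolysis during acidification, and poor separation of the very polar product from inorganic salts. Fallback, from 10 to 11, with a masked sulfate that is neutral and can be chromatographed on silica:
- Reaction of 10 with 2,2,2-trichloroethyl chlorosulfate (Et3N, DMAP, THF, 0 °C) should give 4-{5-hydroxy-6-methoxy-4-oxo-7-[(2,2,2-trichloroethoxy)sulfonyloxy]-4H-chromen-2-yl}phenyl 2,2-dimethylpropanoate F11.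
- Reductive removal of the trichloroethyl group (Zn dust, HCO2NH4, MeOH, rt) should give 11 as its ammonium salt.
- 11 then re-enters step 8 at the methanolysis stage.

## Further compounds

F1 | step 6 | 2-methoxy-1,3-di(propan-2-yloxy)benzene | COc1c(OC(C)C)cccc1OC(C)C
F2 | step 6 | 2-[4-methoxy-3,5-di(propan-2-yloxy)phenyl]-4,4,5,5-tetramethyl-1,3,2-dioxaborolane | COc1c(OC(C)C)cc(B2OC(C)(C)C(C)(C)O2)cc1OC(C)C
F3 | step 6 | 4-methoxy-3,5-di(propan-2-yloxy)phenol | COc1c(OC(C)C)cc(O)cc1OC(C)C
F4 | step 6 | 1-[6-hydroxy-3-methoxy-2,4-di(propan-2-yloxy)phenyl]ethan-1-one | COc1c(OC(C)C)cc(O)c(C(C)=O)c1OC(C)C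
F5 | step 6 | 4-{3-[6-hydroxy-3-methoxy-2,4-di(propan-2-yloxy)phenyl]-3-oxopropanoyl}phenyl 2,2-dimethylpropanoate | COc1c(OC(C)C)cc(O)c(C(=O)CC(=O)c2ccc(OC(=O)C(C)(C)C)cc2)c1OC(C)C
F6 | step 5 | 4-formylphenyl 2,2-dimethylpropanoate | CC(C)(C)C(=O)Oc1ccc(C=O)cc1
F7 | step 5 | 4-{1-hydroxy-3-[3-methoxy-2,4-di(propan-2-yloxy)phenyl]-3-oxopropyl}phenyl 2,2-dimethylpropanoate (racemic) | COc1c(OC(C)C)ccc(C(=O)CC(O)c2ccc(OC(=O)C(C)(C)C)cc2)c1OC(C)C
F8 | step 7 | 1-[2,4-bis(benzyloxy)-3-methoxyphenyl]ethan-1-one | COc1c(OCc2ccccc2)ccc(C(C)=O)c1OCc1ccccc1
F9 | step 7 | 4-{3-[2,4-bis(benzyloxy)-3-methoxyphenyl]-3-oxopropanoyl}phenyl 2,2-dimethylpropanoate | COc1c(OCc2ccccc2)ccc(C(=O)CC(=O)c2ccc(OC(=O)C(C)(C)C)cc2)c1OCc1ccccc1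
F10 | step 7 | 4-[5,7-bis(benzyloxy)-6-methoxy-4-oxo-4H-chromen-2-yl]phenyl 2,2-dimethylpropanoate | COc1c(OCc2ccccc2)cc2oc(-c3ccc(OC(=O)C(C)(C)C)cc3)cc(=O)c2c1OCc1ccccc1
F11 | step 8 | 4-{5-hydroxy-6-methoxy-4-oxo-7-[(2,2,2-trichloroethoxy)sulfonyloxy]-4H-chromen-2-yl}phenyl 2,2-dimethylpropanoate | COc1c(OS(=O)(=O)OCC(Cl)(Cl)Cl)cc2oc(-c3ccc(OC(=O)C(C)(C)C)cc3)cc(=O)c2c1O
A1 | alternative 1 | 2-[4-(benzyloxy)phenyl]-5,7-dihydroxy-6-methoxy-4H-chromen-4-one (4'-O-benzylhispidulin) | COc1c(O)cc2oc(-c3ccc(OCc4ccccc4)cc3)cc(=O)c2c1O
A2 | alternative 1 | 2-[4-(benzyloxy)phenyl]-6-(methanesulfonyl)-4H-pyran-4-one | CS(=O)(=O)c1cc(=O)cc(-c2ccc(OCc3ccccc3)cc2)o1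
A3 | alternative 1 | 1,2-dimethoxy-1,3-bis(trimethylsilyloxy)buta-1,3-diene (geometry of the ketene acetal double bond not defined) | C=C(O[Si](C)(C)C)C(OC)=C(OC)O[Si](C)(C)C
A4 | alternative 2 | 2-[4-(benzyloxy)phenyl]-6-methoxy-5,7-bis(methoxymethoxy)-4H-chromen-4-one | COc1c(OCOC)cc2oc(-c3ccc(OCc4ccccc4)cc3)cc(=O)c2c1OCOC
A5 | alternative 2 | 2-iodo-4-methoxy-3,5-bis(methoxymethoxy)phenol | COCOc1cc(O)c(I)c(OCOC)c1OC
A6 | alternative 2 | 1-(benzyloxy)-4-ethynylbenzene | C#Cc1ccc(OCc2ccccc2)cc1
A7 | alternative 2 | carbon monoxide | [C-]#[O+]
A8 | alternative 3 | 4-[5,7-bis(benzyloxy)-6-methoxy-4-oxo-4H-chromen-2-yl]phenyl 2,2-dimethylpropanoate | COc1c(OCc2ccccc2)cc2oc(-c3ccc(OC(=O)C(C)(C)C)cc3)cc(=O)c2c1OCc1ccccc1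
A9 | alternative 3 | 3,5-bis(benzyloxy)-4-methoxy-2-(trimethylsilyl)phenyl trifluoromethanesulfonate | COc1c(OCc2ccccc2)cc(OS(=O)(=O)C(F)(F)F)c([Si](C)(C)C)c1OCc1ccccc1
A10 | alternative 3 | 3,5-bis(benzyloxy)-4-methoxybenzyne (1,2-didehydro-3,5-bis(benzyloxy)-4-methoxybenzene) | COC1=C(OCc2ccccc2)C#CC=C1OCc1ccccc1
A11 | alternative 3 | 3-{4-[(2,2-dimethylpropanoyl)oxy]phenyl}prop-2-ynoic acid | CC(C)(C)C(=O)Oc1ccc(C#CC(=O)O)cc1
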